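**Plan**

- Cuts: first the bond from C8 of coumarin A to the styryl carbon (Heck). Then, in coumarin B, the pyranone bonds O1–C2 and C3=C4 and the C4a–C4 bond (formylation). Then the benzene ring of coumarin B at C8–C8a and C6–C7, with C4a–C8a as the closing bond. Last, the cyclohexene at C1–C6 and C2–C3 (Diels–Alder).
- Feature used: in coumarin B, benzene carbon C8 bears the cyclohexenyl carbon and lies between the oxygen-bearing C8a and C7; C5–OMe is para to it, and C6–H and C4a complete the ring. This 2-alkylphloroglucinol pattern with three differentiated oxygens is what a vinylketene plus ynol ether benzannulation delivers.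
- Forward order: cyclohexene ring, then benzene ring B on the cyclohexenyl carbon, then pyranone B, then attachment of preformed coumarin A.
- Stereochemistry: both stereocentres come from one catalytic enantioselective endo Diels–Alder reaction (step 4). No later step touches them. The E-alkene follows from the Heck syn-insertion/syn-elimination.

Key step: step 11

Assumption: in step 4 the (S)-configured oxazaborolidinium ion is taken to expose the Re face at C2 of bound methacrolein; if the sense proves opposite, the (R)-catalyst is used with no other change.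

**Route**

Step 1
Reactants: 1 methacrolein; 2 triethyl phosphonoacetate
Product: 3 ethyl (2E)-4-methylpenta-2,4-dienoate
Conditions: NaH, THF, 0 °C → rt
Reagents that add atoms: none
Why: Horner–Wadsworth–Emmons olefination of an enal with a stabilised phosphonate anion is reliably E-selective and leaves the 1,1-disubstituted alkene untouched.

Step 2
Reactants: 3 ethyl (2E)-4-methylpenta-2,4-dienoate
Product: 4 (2E)-4-methylpenta-2,4-dien-1-ol
Conditions: i-Bu2AlH, CH2Cl2, −78 → 0 °C
Reagents that add atoms: none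
Why: 1,2-reduction of a conjugated ester by an aluminium hydride at low temperature should give the allylic alcohol without conjugate reduction.

Step 3
Reactants: 4 (2E)-4-methylpenta-2,4-dien-1-ol
Product: 5 tert-butyl(dimethyl){[(2E)-4-methylpenta-2,4-dien-1-yl]oxy}silane
Conditions: TBSCl, imidazole, DMF, 0 °C → rt
Reagents that add atoms: tert-butyl(chloro)dimethylsilane, CC(C)(C)[Si](C)(C)Cl
Why: standard silylation of a primary alcohol gives a bulky, weakly Lewis-basic ether that the cationic boron catalyst of step 4 should tolerate.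

Step 4
Reactants: 5 tert-butyl(dimethyl){[(2E)-4-methylpenta-2,4-dien-1-yl]oxy}silane; 1 methacrolein
Product: 6 (1S,2R)-2-({[tert-butyl(dimethyl)silyl]oxy}methyl)-1,4-dimethylcyclohex-3-ene-1-carbaldehyde
Conditions: 1 (3 equiv), (S)-3,3-diphenyl-1-(2-methylphenyl)tetrahydro-1H,3H-pyrrolo[1,2-c][1,3,2]oxazaborole (20 mol%), Tf2NH (17 mol%), CH2Cl2, −78 → −40 °C
Reagents that add atoms: none
Why: catalytic enantioselective Diels–Alder reaction in which the oxazaborolidinium ion binds methacrolein s-trans and shields one face of its C2, fixing the quaternary centre as (1S); the 1-substituent and 3-methyl group of the diene both direct the formyl-bearing carbon to the substituted diene terminus, and the endo transition state (formyl under the diene, α-methyl outside) places CHO cis to CH2OTBS, setting C2 as (R).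

Step 5
Reactants: 6 (1S,2R)-2-({[tert-butyl(dimethyl)silyl]oxy}methyl)-1,4-dimethylcyclohex-3-ene-1-carbaldehyde
Product: 7 tert-butyl{[(1R,6R)-6-ethenyl-3,6-dimethylcyclohex-2-en-1-yl]methoxy}dimethylsilane
Conditions: MePPh3Br, KOt-Bu, THF, 0 °C → rt
Reagents that add atoms: methyltriphenylphosphonium bromide, C[P+](c1ccccc1)(c1ccccc1)c1ccccc1.[Br-]
Why: Wittig methylenation of a non-enolisable α-quaternary aldehyde cannot epimerise either centre.

Step 6
Reactants: 7 tert-butyl{[(1R,6R)-6-ethenyl-3,6-dimethylcyclohex-2-en-1-yl]methoxy}dimethylsilane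
Product: 8 [(1R,6R)-6-ethenyl-3,6-dimethylcyclohex-2-en-1-yl]methanol
Conditions: n-Bu4NF, THF, 0 °C → rt
Reagents that add atoms: none
Why: fluoride cleavage of a primary silyl ether is routine and leaves both alkenes untouched.

Step 7
Reactants: 8 [(1R,6R)-6-ethenyl-3,6-dimethylcyclohex-2-en-1-yl]methanol
Product: 9 (1R,6R)-6-ethenyl-3,6-dimethylcyclohex-2-ene-1-carbaldehyde
Conditions: Dess–Martin periodinane, NaHCO3, CH2Cl2, 0 °C; used at once
Reagents that add atoms: none
Why: buffered Dess–Martin oxidation is near-neutral and should give the α-branched β,γ-unsaturated aldehyde without epimerisation or double-bond migration.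

Step 8
Reactants: 9 (1R,6R)-6-ethenyl-3,6-dimethylcyclohex-2-ene-1-carbaldehyde
Product: 10 (3S,4R)-3-(2,2-dibromoethenyl)-4-ethenyl-1,4-dimethylcyclohex-1-ene
Conditions: CBr4, PPh3, Zn, CH2Cl2, rt; then 9, 0 °C → rt
Reagents that add atoms: carbon tetrabromide, BrC(Br)(Br)Br
Why: Corey–Fuchs dibromo-olefination with the preformed, non-basic ylide Ph3P=CBr2 homologates the sensitive aldehyde under neutral conditions (the descriptor at the ring CH changes only through the priority rules).

Step 9
Reactants: 10 (3S,4R)-3-(2,2-dibromoethenyl)-4-ethenyl-1,4-dimethylcyclohex-1-ene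
Product: 13 ({[(1R,6R)-6-ethenyl-3,6-dimethylcyclohex-2-en-1-yl]ethynyl}oxy)tri(propan-2-yl)silane, via lithium acetylide 11 (not isolated), via lithium ynolate 12 (not isolated)
Conditions: n-BuLi (2.05 equiv), THF, −78 °C; t-BuOOLi (from t-BuOOH and LiN(SiMe3)2), −78 → 0 °C; i-Pr3SiOTf, −78 °C
Reagents that add atoms: tert-butyl hydroperoxide, CC(C)(C)OO; triisopropylsilyl trifluoromethanesulfonate, CC(C)[Si](OS(=O)(=O)C(F)(F)F)(C(C)C)C(C)C
Why: the second stage of the Corey–Fuchs sequence gives the lithium acetylide, which lithium tert-butyl peroxide oxidises to the ynolate (the established ynolate synthesis from terminal alkynes), and the bulky silyl triflate should then silylate on oxygen.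

Step 10
Reactants: 14 cyclobutane-1,3-dione
Product: 15 3-methoxycyclobut-2-en-1-one
Conditions: Me3SiCHN2, MeOH–Et2O, 0 °C; used freshly prepared
Reagents that add atoms: (trimethylsilyl)diazomethane, C[Si](C)(C)C=[N+]=[N-]
Why: the enol form of the dione is a strong vinylogous acid and is O-methylated by diazomethane released in situ; the symmetric dione can give only one vinylogous ester.

Step 11
Reactants: 13 ({[(1R,6R)-6-ethenyl-3,6-dimethylcyclohex-2-en-1-yl]ethynyl}oxy)tri(propan-2-yl)silane; 15 3-methoxycyclobut-2-en-1-one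
Product: 20 2-[(1R,6R)-6-ethenyl-3,6-dimethylcyclohex-2-en-1-yl]-5-methoxy-3-{[tri(propan-2-yl)silyl]oxy}phenol, via vinylketene 16 (not isolated), via vinylcyclobutenone 17 (not isolated), via dienylketene 18 (not isolated), via cyclohexadienone 19 (not isolated)
Conditions: 15 (2 equiv, added in portions), toluene, 80 °C, then 110 °C, sealed tube
Reagents that add atoms: none
Why: Heating opens 15 by 4π electrocyclic cleavage to (1-methoxyethenyl)ketene 16, which adds [2+2] to the ynol ether so that the nucleophilic ring-bound alkyne carbon of 13 attacks the ketene carbonyl carbon, forming C8–C8a and C6–C7 (coumarin numbering) in cyclobutenone 17. A second 4π opening gives dienylketene 18, and the benzene ring is closed at C4a–C8a by 6π electrocyclisation to dienone 19, which tautomerises to the phenol. This is the Danheiser benzannulation of a cyclobutenone with a trialkylsiloxyalkyne, the known route to resorcinol monosilyl ethers. No stereocentre is formed, and the (1R,6R) centres are spectators under these neutral thermal conditions. The selectivity needed is the orientation of the [2+2] addition, fixed by the polarisation of the ynol ether, together with chemoselectivity over the two unactivated alkenes, which are far poorer ketenophiles. The three ring oxygens should emerge differentiated as free OH (future O1), methyl ether (C5) and silyl ether (C7).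

Step 12
Reactants: 20 2-[(1R,6R)-6-ethenyl-3,6-dimethylcyclohex-2-en-1-yl]-5-methoxy-3-{[tri(propan-2-yl)silyl]oxy}phenol
Product: 21 3-[(1R,6R)-6-ethenyl-3,6-dimethylcyclohex-2-en-1-yl]-2-hydroxy-6-methoxy-4-{[tri(propan-2-yl)silyl]oxy}benzaldehyde
Conditions: MgCl2, Et3N, (CH2O)n, MeCN, reflux
Reagents that add atoms: paraformaldehyde (as formaldehyde), C=O
Why: magnesium-phenoxide-directed ortho-formylation (Casnati–Skattebøl conditions) can occur only at the single free position ortho to the hydroxyl, the future C4a.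

Step 13
Reactants: 21 3-[(1R,6R)-6-ethenyl-3,6-dimethylcyclohex-2-en-1-yl]-2-hydroxy-6-methoxy-4-{[tri(propan-2-yl)silyl]oxy}benzaldehyde
Product: 23 8-[(1R,6R)-6-ethenyl-3,6-dimethylcyclohex-2-en-1-yl]-5-methoxy-7-{[tri(propan-2-yl)silyl]oxy}-2H-chromen-2-one, via ester ylide 22 (not isolated)
Conditions: Ph3P=C=C=O, toluene, 110 °C
Reagents that add atoms: (triphenylphosphoranylidene)ketene, O=C=C=P(c1ccccc1)(c1ccccc1)c1ccccc1
Why: the phenol adds to the cumulated ylide to give an aryl phosphoranylideneacetate, whose intramolecular Wittig reaction with the neighbouring formyl group closes the pyranone with the required cis alkene.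

Step 14
Reactants: 23 8-[(1R,6R)-6-ethenyl-3,6-dimethylcyclohex-2-en-1-yl]-5-methoxy-7-{[tri(propan-2-yl)silyl]oxy}-2H-chromen-2-one
Product: 25 8-[(1R,6R)-6-ethenyl-3,6-dimethylcyclohex-2-en-1-yl]-5,7-dimethoxy-2H-chromen-2-one, via tetrabutylammonium phenoxide 24 (not isolated)
Conditions: n-Bu4NF, THF, 0 °C; then MeI, rt
Reagents that add atoms: iodomethane, CI
Why: fluoride cleaves the aryl silyl ether and the resulting tetrabutylammonium phenoxide is methylated in the same flask (Williamson ether synthesis).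

Step 15
Reactants: 26 5,7-dimethoxy-2H-chromen-2-one
Product: 27 8-iodo-5,7-dimethoxy-2H-chromen-2-one
Conditions: N-iodosuccinimide, CF3CO2H (cat.), MeCN, rt
Reagents that add atoms: N-iodosuccinimide, O=C1CCC(=O)N1I
Why: electrophilic aromatic iodination should occur at C8, which is activated ortho/para by both methoxy groups and is less hindered than C6 between them.

Step 16
Reactants: 25 8-[(1R,6R)-6-ethenyl-3,6-dimethylcyclohex-2-en-1-yl]-5,7-dimethoxy-2H-chromen-2-one; 27 8-iodo-5,7-dimethoxy-2H-chromen-2-one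
Product: 28 8-[(E)-2-[(1R,2R)-2-(5,7-dimethoxy-2-oxo-2H-chromen-8-yl)-1,4-dimethylcyclohex-3-en-1-yl]ethenyl]-5,7-dimethoxy-2H-chromen-2-one
Conditions: Pd(OAc)2 (10 mol%), n-Bu4NCl, NaHCO3, DMF, 85 °C
Reagents that add atoms: none
Why: Mizoroki–Heck reaction in which the aryl group adds to the terminal carbon of the monosubstituted alkene and, the neighbouring carbon being quaternary, β-hydride elimination can give only the E-styrene; the coumarin C3=C4 bonds and the trisubstituted ring alkene are far less reactive toward carbopalladation.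

**Compound list**

1 | methacrolein | C=C(C)C=O | starting material
2 | triethyl phosphonoacetate | CCOC(=O)CP(=O)(OCC)OCC | starting material
3 | ethyl (2E)-4-methylpenta-2,4-dienoate | C=C(C)/C=C/C(=O)OCC | intermediate
4 | (2E)-4-methylpenta-2,4-dien-1-ol | C=C(C)/C=C/CO | intermediate
5 | tert-butyl(dimethyl){[(2E)-4-methylpenta-2,4-dien-1-yl]oxy}silane | C=C(C)/C=C/CO[Si](C)(C)C(C)(C)C | intermediate
6 | (1S,2R)-2-({[tert-butyl(dimethyl)silyl]oxy}methyl)-1,4-dimethylcyclohex-3-ene-1-carbaldehyde | O=C[C@@]1(C)CCC(C)=C[C@H]1CO[Si](C)(C)C(C)(C)C | intermediate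
7 | tert-butyl{[(1R,6R)-6-ethenyl-3,6-dimethylcyclohex-2-en-1-yl]methoxy}dimethylsilane | C=C[C@@]1(C)CCC(C)=C[C@H]1CO[Si](C)(C)C(C)(C)C | intermediate
8 | [(1R,6R)-6-ethenyl-3,6-dimethylcyclohex-2-en-1-yl]methanol | C=C[C@@]1(C)CCC(C)=C[C@H]1CO | intermediate
9 | (1R,6R)-6-ethenyl-3,6-dimethylcyclohex-2-ene-1-carbaldehyde | C=C[C@@]1(C)CCC(C)=C[C@H]1C=O | intermediate
10 | (3S,4R)-3-(2,2-dibromoethenyl)-4-ethenyl-1,4-dimethylcyclohex-1-ene | C=C[C@@]1(C)CCC(C)=C[C@H]1C=C(Br)Br | intermediate
11 | lithium [(1R,6R)-6-ethenyl-3,6-dimethylcyclohex-2-en-1-yl]acetylide | C=C[C@@]1(C)CCC(C)=C[C@H]1C#C[Li] | intermediate (not isolated)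
12 | lithium 2-[(1R,6R)-6-ethenyl-3,6-dimethylcyclohex-2-en-1-yl]ethyn-1-olate | C=C[C@@]1(C)CCC(C)=C[C@H]1C#CO[Li] | intermediate (not isolated)
13 | ({[(1R,6R)-6-ethenyl-3,6-dimethylcyclohex-2-en-1-yl]ethynyl}oxy)tri(propan-2-yl)silane | C=C[C@@]1(C)CCC(C)=C[C@H]1C#CO[Si](C(C)C)(C(C)C)C(C)C | intermediate
14 | cyclobutane-1,3-dione | O=C1CC(=O)C1 | starting material
15 | 3-methoxycyclobut-2-en-1-one | COC1=CC(=O)C1 | intermediate
16 | 3-methoxybuta-1,3-dien-1-one [(1-methoxyethenyl)ketene] | C=C(OC)C=C=O | intermediate (not isolated)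
17 | 2-[(1R,6R)-6-ethenyl-3,6-dimethylcyclohex-2-en-1-yl]-4-(1-methoxyethenyl)-3-{[tri(propan-2-yl)silyl]oxy}cyclobut-2-en-1-one (both C4 epimers) | C=C[C@@]1(C)CCC(C)=C[C@H]1C1=C(O[Si](C(C)C)(C(C)C)C(C)C)C(C(=C)OC)C1=O | intermediate (not isolated)
18 | (3E)-2-[(1R,6R)-6-ethenyl-3,6-dimethylcyclohex-2-en-1-yl]-5-methoxy-3-{[tri(propan-2-yl)silyl]oxy}hexa-1,3,5-trien-1-one | C=C[C@@]1(C)CCC(C)=C[C@H]1C(=C=O)/C(O[Si](C(C)C)(C(C)C)C(C)C)=C\C(=C)OC | intermediate (not isolated)
19 | 2-[(1R,6R)-6-ethenyl-3,6-dimethylcyclohex-2-en-1-yl]-5-methoxy-3-{[tri(propan-2-yl)silyl]oxy}cyclohexa-2,4-dien-1-one | C=C[C@@]1(C)CCC(C)=C[C@H]1C1=C(O[Si](C(C)C)(C(C)C)C(C)C)C=C(OC)CC1=O | intermediate (not isolated)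
20 | 2-[(1R,6R)-6-ethenyl-3,6-dimethylcyclohex-2-en-1-yl]-5-methoxy-3-{[tri(propan-2-yl)silyl]oxy}phenol | C=C[C@@]1(C)CCC(C)=C[C@H]1c1c(O)cc(OC)cc1O[Si](C(C)C)(C(C)C)C(C)C | intermediate
21 | 3-[(1R,6R)-6-ethenyl-3,6-dimethylcyclohex-2-en-1-yl]-2-hydroxy-6-methoxy-4-{[tri(propan-2-yl)silyl]oxy}benzaldehyde | C=C[C@@]1(C)CCC(C)=C[C@H]1c1c(O)c(C=O)c(OC)cc1O[Si](C(C)C)(C(C)C)C(C)C | intermediate
22 | 2-[(1R,6R)-6-ethenyl-3,6-dimethylcyclohex-2-en-1-yl]-6-formyl-5-methoxy-3-{[tri(propan-2-yl)silyl]oxy}phenyl (triphenylphosphoranylidene)acetate | C=C[C@@]1(C)CCC(C)=C[C@H]1c1c(OC(=O)C=P(c2ccccc2)(c2ccccc2)c2ccccc2)c(C=O)c(OC)cc1O[Si](C(C)C)(C(C)C)C(C)C | intermediate (not isolated)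
23 | 8-[(1R,6R)-6-ethenyl-3,6-dimethylcyclohex-2-en-1-yl]-5-methoxy-7-{[tri(propan-2-yl)silyl]oxy}-2H-chromen-2-one | C=C[C@@]1(C)CCC(C)=C[C@H]1c1c(O[Si](C(C)C)(C(C)C)C(C)C)cc(OC)c2ccc(=O)oc12 | intermediate
24 | tetrabutylammonium 8-[(1R,6R)-6-ethenyl-3,6-dimethylcyclohex-2-en-1-yl]-5-methoxy-2-oxo-2H-chromen-7-olate | C=C[C@@]1(C)CCC(C)=C[C@H]1c1c([O-])cc(OC)c2ccc(=O)oc12.CCCC[N+](CCCC)(CCCC)CCCC | intermediate (not isolated)
25 | 8-[(1R,6R)-6-ethenyl-3,6-dimethylcyclohex-2-en-1-yl]-5,7-dimethoxy-2H-chromen-2-one | C=C[C@@]1(C)CCC(C)=C[C@H]1c1c(OC)cc(OC)c2ccc(=O)oc12 | intermediate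
26 | 5,7-dimethoxy-2H-chromen-2-one | COc1cc(OC)c2ccc(=O)oc2c1 | starting material
27 | 8-iodo-5,7-dimethoxy-2H-chromen-2-one | COc1cc(OC)c2ccc(=O)oc2c1I | intermediate
28 | 8-[(E)-2-[(1R,2R)-2-(5,7-dimethoxy-2-oxo-2H-chromen-8-yl)-1,4-dimethylcyclohex-3-en-1-yl]ethenyl]-5,7-dimethoxy-2H-chromen-2-one | COc1cc(OC)c2ccc(=O)oc2c1/C=C/[C@@]1(C)CCC(C)=C[C@H]1c1c(OC)cc(OC)c2ccc(=O)oc12 | target

**Step count and risks**

Total steps: 16. Longest linear sequence: 14 (steps 1–9, 11–14 and 16); steps 10 and 15 are side branches.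

Step 11 (most at risk). The fragile alkoxycyclobutenone may be consumed by ketene self-condensation, or excess ketene may acylate the product phenol, before the hindered ynol ether is engaged. Prolonged heating may also cause a 1,3-silyl shift of the ynol ether to a silylketene. Fallback: the same ketene 16 is generated photochemically at room temperature.
- Commercial 3,3-dimethoxybutan-2-one is heated with catalytic TsOH while methanol distils out, giving 3-methoxybut-3-en-2-one F1.
- Its lithium enolate (LiN(SiMe3)2, THF, −78 °C) is trifluoroacetylated with CF3CO2CH2CF3 to 1,1,1-trifluoro-5-methoxyhex-5-ene-2,4-dione F2.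
- Deacylative diazo transfer (MsN3, Et3N, H2O, MeCN) gives 1-diazo-3-methoxybut-3-en-2-one F3.
- Irradiation of F3 with 13 in ClCH2CH2Cl (medium-pressure Hg lamp, rt) should trigger a Wolff rearrangement to 16, which 13 traps as in step 11; brief warming to 80 °C completes the passage through 17–19.
- The fallback sets out from 13 and rejoins the route at 20.

Step 4. Endo/exo discrimination or facial selectivity may be insufficient with this diene, or the acid may degrade the diene. Fallback: the relative configuration is enforced by a cis-fused lactone and the absolute configuration by an auxiliary.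
- (R)-4-Benzyloxazolidin-2-one is N-acylated (n-BuLi, acryloyl chloride) to (4R)-4-benzyl-3-(prop-2-enoyl)-1,3-oxazolidin-2-one F4.
- Its Et2AlCl-promoted Diels–Alder reaction with 5 at −78 °C (chelated s-cis imide, diene anti to benzyl, endo) should give (4R)-4-benzyl-3-{[(1S,6R)-6-({[tert-butyl(dimethyl)silyl]oxy}methyl)-4-methylcyclohex-3-en-1-yl]carbonyl}-1,3-oxazolidin-2-one F5. Only the CH2O-bearing centre of F5 needs to be correct.
- n-Bu4NF frees the alkoxide, which closes onto the cis imide carbonyl and expels the auxiliary, giving (3aR,7aS)-5-methyl-3a,6,7,7a-tetrahydro-2-benzofuran-1(3H)-one F6.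
- LiN(i-Pr)2 then MeI methylates the ring-fusion enolate; the five-membered lactone should stay cis-fused, giving (3aR,7aS)-5,7a-dimethyl-3a,6,7,7a-tetrahydro-2-benzofuran-1(3H)-one F7.
- i-Bu2AlH at −78 °C gives (3aR,7aS)-5,7a-dimethyl-1,3,3a,6,7,7a-hexahydro-2-benzofuran-1-ol F8, and excess Ph3P=CH2 opens this lactol to the vinyl alcohol.
- The fallback sets out from 5 and rejoins the route at 8.

Step 9. Oxygen transfer to the hindered acetylide may be incomplete, silylation may go to carbon, or over-metalation at the allylic–propargylic carbon may erode its configuration. Fallback: the ynolate is reached by Kowalski ester homologation.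
- Pinnick oxidation of 9 (NaClO2, NaH2PO4, 2-methylbut-2-ene, t-BuOH–H2O) gives (1R,6R)-6-ethenyl-3,6-dimethylcyclohex-2-ene-1-carboxylic acid F9.
- Me3SiCHN2 in MeOH gives methyl (1R,6R)-6-ethenyl-3,6-dimethylcyclohex-2-ene-1-carboxylate F10.
- LiCHBr2 (from CH2Br2 and lithium 2,2,6,6-tetramethylpiperidide, THF, −78 °C) then LiN(SiMe3)2 converts F10 into lithium 2,2-dibromo-1-[(1R,6R)-6-ethenyl-3,6-dimethylcyclohex-2-en-1-yl]ethen-1-olate F11.
- n-BuLi induces bromine–lithium exchange and a 1,2-shift of the ring carbon with retention, giving ynolate 12, which i-Pr3SiOTf silylates.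
- The fallback sets out from 9 and rejoins the route at 13.

**Further compounds**

F1 | step 11 | 3-methoxybut-3-en-2-one | C=C(OC)C(C)=O
F2 | step 11 | 1,1,1-trifluoro-5-methoxyhex-5-ene-2,4-dione | C=C(OC)C(=O)CC(=O)C(F)(F)F
F3 | step 11 | 1-diazo-3-methoxybut-3-en-2-one | C=C(OC)C(=O)C=[N+]=[N-]
F4 | step 4 | (4R)-4-benzyl-3-(prop-2-enoyl)-1,3-oxazolidin-2-one | C=CC(=O)N1C(=O)OC[C@H]1Cc1ccccc1
F5 | step 4 | (4R)-4-benzyl-3-{[(1S,6R)-6-({[tert-butyl(dimethyl)silyl]oxy}methyl)-4-methylcyclohex-3-en-1-yl]carbonyl}-1,3-oxazolidin-2-one | O=C([C@H]1CCC(C)=C[C@H]1CO[Si](C)(C)C(C)(C)C)N1C(=O)OC[C@H]1Cc1ccccc1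
F6 | step 4 | (3aR,7aS)-5-methyl-3a,6,7,7a-tetrahydro-2-benzofuran-1(3H)-one | O=C2[C@H]1CCC(C)=C[C@H]1CO2
F7 | step 4 | (3aR,7aS)-5,7a-dimethyl-3a,6,7,7a-tetrahydro-2-benzofuran-1(3H)-one | O=C2[C@@]1(C)CCC(C)=C[C@H]1CO2
F8 | step 4 | (3aR,7aS)-5,7a-dimethyl-1,3,3a,6,7,7a-hexahydro-2-benzofuran-1-ol (both anomers) | OC2[C@@]1(C)CCC(C)=C[C@H]1CO2
F9 | step 9 | (1R,6R)-6-ethenyl-3,6-dimethylcyclohex-2-ene-1-carboxylic acid | C=C[C@@]1(C)CCC(C)=C[C@H]1C(=O)O
F10 | step 9 | methyl (1R,6R)-6-ethenyl-3,6-dimethylcyclohex-2-ene-1-carboxylate | C=C[C@@]1(C)CCC(C)=C[C@H]1C(=O)OC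
F11 | step 9 | lithium 2,2-dibromo-1-[(1R,6R)-6-ethenyl-3,6-dimethylcyclohex-2-en-1-yl]ethen-1-olate | C=C[C@@]1(C)CCC(C)=C[C@H]1C(O[Li])=C(Br)Br
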